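**Plan**
- Retrosynthesis: the three aryl O–CH3 bonds are cut last, and the resorcinol ring is then read as a 2-chlorocyclohexane-1,3-dione (the arene plus HCl).
- Enabling feature: C4, the single CH of the central ring, sits between the oxygenated carbons C3 and C5. Cutting C3–C4 and C4–C5 removes it as a one-carbon carbene unit and leaves the five-membered ring C3–C5–C6–C1–C2 with vicinal oxygens on a double bond, the bis(silyl) enediol ether of an acyloin.
- Cutting C3–C5 (acyloin condensation) opens that ring to a symmetric glutarate. Its C2–CH2Ar and C6–CH2Ar bonds are cut as two successive enolate benzylations, and C1–C2 and C1–C6 as a Knoevenagel–Michael union of one aldehyde with two malonates.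
- Forward: chain assembly (steps 1–4), five-membered ring by acyloin closure (step 5), expansion to the six-membered ring by dichlorocarbene insertion of C4 (step 6), aromatization (step 7), demethylation (step 8).
- Stereochemistry: the target has no stereocenter. The sp3 centers at C1, C2 and C6 of the intermediates are carried as diastereomer mixtures and vanish when the ring becomes aromatic.

Key step: step 6

Remark: ring atoms are numbered as in the target throughout (C1 arylethyl, C2 and C6 benzyl, C3 and C5 oxygen, C4 hydrogen). The 1,3-diones are drawn as diketones although their enol forms are expected to predominate.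

**Step 1**
Reactants: 1 3-(4-methoxyphenyl)propanal; 2 dimethyl malonate (2.3 equiv)
Product: 4 tetramethyl 2-[2-(4-methoxyphenyl)ethyl]propane-1,1,3,3-tetracarboxylate, via alkylidene malonate 3 (not isolated)
Conditions: piperidine (0.1 equiv), AcOH (0.1 equiv), toluene, reflux, Dean–Stark; then NaOMe (0.2 equiv), MeOH, rt
Reagents that add atoms: none
Why: Knoevenagel condensation gives the alkylidene malonate 3, a strong Michael acceptor that should take up the second malonate under methoxide catalysis, the classical entry to 3-substituted glutaric acid derivatives; the new CH carries two identical malonyl groups, so no stereocenter arises.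

**Step 2**
Reactants: 4 tetramethyl 2-[2-(4-methoxyphenyl)ethyl]propane-1,1,3,3-tetracarboxylate
Product: 5 dimethyl 3-[2-(4-methoxyphenyl)ethyl]pentanedioate
Conditions: NaCl (4 equiv), H2O (4 equiv), DMSO, 160 °C
Reagents that add atoms: none
Why: Krapcho dealkoxycarbonylation, in which chloride demethylates one ester of each malonate, the carboxylate loses CO2 and water protonates the ester enolate, should leave the anisyl ether and the two remaining esters untouched and gives an achiral diester.

**Step 3**
Reactants: 5 dimethyl 3-[2-(4-methoxyphenyl)ethyl]pentanedioate; 6 4-methoxybenzyl bromide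
Product: 7 dimethyl 2-(4-methoxybenzyl)-3-[2-(4-methoxyphenyl)ethyl]pentanedioate (mixture of diastereomers)
Conditions: LiN(iPr)2 (1.05 equiv), THF, −78 °C; then 6 (1.05 equiv), −78 to −20 °C; aq. NH4Cl
Reagents that add atoms: none
Why: Kinetic lithium ester enolate alkylation (SN2) with a reactive benzylic bromide should benzylate one of the two equivalent α-CH2 groups, a near-stoichiometric amount of base and electrophile keeping the reaction at the mono-alkylation stage; the two stereocenters that arise are formed without control, which is harmless because they are lost on aromatization.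

**Step 4**
Reactants: 7 dimethyl 2-(4-methoxybenzyl)-3-[2-(4-methoxyphenyl)ethyl]pentanedioate; 6 4-methoxybenzyl bromide
Product: 8 dimethyl 2,4-bis(4-methoxybenzyl)-3-[2-(4-methoxyphenyl)ethyl]pentanedioate (mixture of diastereomers)
Conditions: LiN(iPr)2 (1.2 equiv), THF, −78 °C; then 6 (1.3 equiv), −78 °C to rt; aq. NH4Cl
Reagents that add atoms: none
Why: A second kinetic ester enolate alkylation should place the benzyl group on the other arm, because the hindered amide base removes a proton from the remaining α-CH2 faster than from the already benzylated α-CH; the new stereocenter is again formed without control and the diastereomer mixture is carried on.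

**Step 5**
Reactants: 8 dimethyl 2,4-bis(4-methoxybenzyl)-3-[2-(4-methoxyphenyl)ethyl]pentanedioate
Product: 9 1,2-bis(trimethylsilyloxy)-3,5-bis(4-methoxybenzyl)-4-[2-(4-methoxyphenyl)ethyl]cyclopent-1-ene (mixture of diastereomers)
Conditions: Na (4.4 equiv, dispersion), Me3SiCl (5 equiv), toluene, reflux, Ar; filtered and concentrated under Ar, used crude
Reagents that add atoms: chlorotrimethylsilane, C[Si](C)(C)Cl
Why: In the Rühlmann variant of the acyloin condensation, sodium should reduce both ester groups to ketyl radical anions that couple to form the C3–C5 bond of a five-membered ring, and Me3SiCl traps the enediolate as the bis(silyl) ether and scavenges methoxide so that base-induced condensations do not compete; no new stereocenter is formed.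

**Step 6**
Reactants: 9 1,2-bis(trimethylsilyloxy)-3,5-bis(4-methoxybenzyl)-4-[2-(4-methoxyphenyl)ethyl]cyclopent-1-ene; 10 sodium trichloroacetate
Product: 13 2-chloro-4,6-bis(4-methoxybenzyl)-5-[2-(4-methoxyphenyl)ethyl]cyclohexane-1,3-dione (mixture of diastereomers), via dichlorocyclopropane 11 (not isolated), via chloro silyloxy enone 12 (not isolated)
Conditions: Cl3CCO2Na (3 equiv), DME, reflux, Ar; then 1 M HCl, THF, 0 °C
Reagents that add atoms: none
Why: Proposed new method: thermal decarboxylation of Cl3CCO2Na releases dichlorocarbene under neutral, aprotic conditions, and this electrophilic carbene should add in a cheletropic [2+1] manner to the C3=C5 double bond, forming the C3–C4 and C4–C5 bonds of dichlorocyclopropane 11. The strained bicyclo[3.1.0]hexane should then ionize its endo chloride while the shared C3–C5 bond opens in a disrotatory two-electron electrocyclic process, so the six-membered ring arises by expansion of the five-membered ring and not by a cyclization. The resulting 2-chloroallyl cation is stabilized at both termini by silyloxy groups, gives up one silyl group to chloride to form 12, and the remaining silyl enol ether is hydrolysed on acidic work-up to 13. The closest known reactions are the dihalocarbene one-carbon ring expansion of cyclic silyl enol ethers to 2-halo-2-enones and the cyclopropanation with ring enlargement of acyloin-derived bis(silyloxy)alkenes to 1,3-diones; their combination on a fully substituted enediol ether is what is new. No stereocenter of consequence is created, since C4 is sp2 in the enol form of 13 and the configurations at C1, C2 and C6 are inherited as a mixture and erased later. The step needs chemoselectivity for the enediol double bond over the three anisyl rings and the benzylic C–H bonds, which the far higher nucleophilicity of the dioxygenated tetrasubstituted alkene should secure, and it needs the silyl ethers to survive until the carbene has added, which the base-free and water-free carbene source should secure.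

**Step 7**
Reactants: 13 2-chloro-4,6-bis(4-methoxybenzyl)-5-[2-(4-methoxyphenyl)ethyl]cyclohexane-1,3-dione
Product: 15 4,6-bis(4-methoxybenzyl)-5-[2-(4-methoxyphenyl)ethyl]benzene-1,3-diol, via rearranged chlorodione 14 (not isolated)
Conditions: LiCl (5 equiv), DMF, 120 °C, Ar
Reagents that add atoms: none
Why: Proposed new method: in the weakly acidic, chloride-rich medium the chlorodione should enolize towards C6, chloride should add at C6 in an SN2' sense with loss of the chloride from C4 to give isomer 14, in which chlorine is α to a carbonyl and adjacent to the C1 hydrogen, and 14 should lose HCl across C6–C1 as α-halo ketones do with LiCl in DMF, after which the dienone tautomerizes to the arene; the closest known reactions are the halogen migration and dehydrohalogenation of 2-halocyclohexane-1,3-diones to resorcinols on heating in DMF and the LiCl/DMF dehydrohalogenation of α-halo ketones, and base is left out to avoid Favorskii-type ring contraction.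

**Step 8**
Reactants: 15 4,6-bis(4-methoxybenzyl)-5-[2-(4-methoxyphenyl)ethyl]benzene-1,3-diol
Product: 16 4,6-bis(4-hydroxybenzyl)-5-[2-(4-hydroxyphenyl)ethyl]benzene-1,3-diol (CNP0326726.0)
Conditions: BBr3 (8 equiv), CH2Cl2, −78 °C to rt; then H2O
Reagents that add atoms: none
Why: Lewis acid-mediated aryl methyl ether cleavage, in which BBr3 coordinates each methoxy oxygen, bromide removes the methyl group as MeBr and the aryl borates are hydrolysed on work-up, should free the three phenols while the diarylmethane and arylethyl C–C bonds stay intact; no stereocenter is involved.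

**Compound list**
1 | 3-(4-methoxyphenyl)propanal | COc1ccc(CCC=O)cc1 | starting material
2 | dimethyl malonate | COC(=O)CC(=O)OC | starting material
3 | dimethyl 2-[3-(4-methoxyphenyl)propylidene]malonate | COc1ccc(CCC=C(C(=O)OC)C(=O)OC)cc1 | intermediate
4 | tetramethyl 2-[2-(4-methoxyphenyl)ethyl]propane-1,1,3,3-tetracarboxylate | COc1ccc(CCC(C(C(=O)OC)C(=O)OC)C(C(=O)OC)C(=O)OC)cc1 | intermediate
5 | dimethyl 3-[2-(4-methoxyphenyl)ethyl]pentanedioate | COc1ccc(CCC(CC(=O)OC)CC(=O)OC)cc1 | intermediate
6 | 4-methoxybenzyl bromide | COc1ccc(CBr)cc1 | starting material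
7 | dimethyl 2-(4-methoxybenzyl)-3-[2-(4-methoxyphenyl)ethyl]pentanedioate (mixture of diastereomers) | COc1ccc(CCC(CC(=O)OC)C(Cc2ccc(OC)cc2)C(=O)OC)cc1 | intermediate
8 | dimethyl 2,4-bis(4-methoxybenzyl)-3-[2-(4-methoxyphenyl)ethyl]pentanedioate (mixture of diastereomers) | COc1ccc(CCC(C(Cc2ccc(OC)cc2)C(=O)OC)C(Cc2ccc(OC)cc2)C(=O)OC)cc1 | intermediate
9 | 1,2-bis(trimethylsilyloxy)-3,5-bis(4-methoxybenzyl)-4-[2-(4-methoxyphenyl)ethyl]cyclopent-1-ene (mixture of diastereomers) | COc1ccc(CCC2C(Cc3ccc(OC)cc3)C(O[Si](C)(C)C)=C(O[Si](C)(C)C)C2Cc2ccc(OC)cc2)cc1 | intermediate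
10 | sodium trichloroacetate | [Na+].[O-]C(=O)C(Cl)(Cl)Cl | starting material
11 | 6,6-dichloro-2,4-bis(4-methoxybenzyl)-3-[2-(4-methoxyphenyl)ethyl]-1,5-bis(trimethylsilyloxy)bicyclo[3.1.0]hexane (mixture of diastereomers) | COc1ccc(CCC2C(Cc3ccc(OC)cc3)C3(O[Si](C)(C)C)C(Cl)(Cl)C3(O[Si](C)(C)C)C2Cc2ccc(OC)cc2)cc1 | intermediate
12 | 2-chloro-4,6-bis(4-methoxybenzyl)-5-[2-(4-methoxyphenyl)ethyl]-3-(trimethylsilyloxy)cyclohex-2-en-1-one (mixture of diastereomers) | COc1ccc(CCC2C(Cc3ccc(OC)cc3)C(=O)C(Cl)=C(O[Si](C)(C)C)C2Cc2ccc(OC)cc2)cc1 | intermediate
13 | 2-chloro-4,6-bis(4-methoxybenzyl)-5-[2-(4-methoxyphenyl)ethyl]cyclohexane-1,3-dione (mixture of diastereomers) | COc1ccc(CCC2C(Cc3ccc(OC)cc3)C(=O)C(Cl)C(=O)C2Cc2ccc(OC)cc2)cc1 | intermediate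
14 | 4-chloro-4,6-bis(4-methoxybenzyl)-5-[2-(4-methoxyphenyl)ethyl]cyclohexane-1,3-dione (mixture of diastereomers) | COc1ccc(CCC2C(Cc3ccc(OC)cc3)C(=O)CC(=O)C2(Cl)Cc2ccc(OC)cc2)cc1 | intermediate
15 | 4,6-bis(4-methoxybenzyl)-5-[2-(4-methoxyphenyl)ethyl]benzene-1,3-diol | COc1ccc(CCc2c(Cc3ccc(OC)cc3)c(O)cc(O)c2Cc2ccc(OC)cc2)cc1 | intermediate
16 | 4,6-bis(4-hydroxybenzyl)-5-[2-(4-hydroxyphenyl)ethyl]benzene-1,3-diol (CNP0326726.0, achiral) | Oc1ccc(CCc2c(Cc3ccc(O)cc3)c(O)cc(O)c2Cc2ccc(O)cc2)cc1 | target

**Step count**
Total: 8 steps. Longest linear sequence: 8 steps (from aldehyde 1).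

**Steps most likely to fail**

Step 6. The silyl groups may be lost before the carbene arrives, the carbene may add only slowly to the hindered tetrasubstituted double bond, or the ring-opened cation may be diverted before it sheds its silyl group. The fallback sets out from 9 and uses a methylene carbenoid followed by a separate oxidation. Et2Zn and CH2I2 in toluene at 0 °C to rt (Simmons–Smith cyclopropanation) should give 2,4-bis(4-methoxybenzyl)-3-[2-(4-methoxyphenyl)ethyl]-1,5-bis(trimethylsilyloxy)bicyclo[3.1.0]hexane F1. FeCl3 (2.2 equiv) in DMF at 0 °C to rt should open the shared bond oxidatively with one-carbon ring enlargement to 4,6-bis(4-methoxybenzyl)-5-[2-(4-methoxyphenyl)ethyl]cyclohexane-1,3-dione F2. Br2 (1.0 equiv) in DMF at 0 °C should then brominate between the carbonyls to 2-bromo-4,6-bis(4-methoxybenzyl)-5-[2-(4-methoxyphenyl)ethyl]cyclohexane-1,3-dione F3, which on warming to 80 °C in the same flask is expected to lose HBr. The route is rejoined at 15.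

Step 7. The chlorine may fail to leave the carbon between the two carbonyls, so that dehydrochlorination stalls, or prolonged heating may degrade the chlorodione. The fallback sets out from 13. Zn dust in AcOH at rt should remove the chlorine reductively to give 4,6-bis(4-methoxybenzyl)-5-[2-(4-methoxyphenyl)ethyl]cyclohexane-1,3-dione F2, the same compound as in the fallback to step 6. I2 (2 equiv) in MeOH at reflux should aromatize it with O-methylation to 1,5-dimethoxy-2,4-bis(4-methoxybenzyl)-3-[2-(4-methoxyphenyl)ethyl]benzene F4; any monomethyl ether formed alongside converges in the next operation. BBr3 (12 equiv) in CH2Cl2, as in step 8, should then cleave all five methyl ethers. The route is rejoined at 16.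

Step 4. Deprotonation may not discriminate cleanly between the free α-CH2 and the benzylated α-CH, proton exchange between enolates may lead to double benzylation at one α-carbon, or the alkylation of the hindered enolate may stay incomplete. The fallback sets out from 4, before the dealkoxycarbonylation, and alkylates the soft malonate anions instead. NaH (2.2 equiv) and 6 (2.4 equiv) in DMF at 0 °C to rt should give tetramethyl 1,5-bis(4-methoxyphenyl)-3-[2-(4-methoxyphenyl)ethyl]pentane-2,2,4,4-tetracarboxylate F5. A double Krapcho dealkoxycarbonylation (NaCl, H2O, DMSO, 170 °C) should then deliver the diester. The route is rejoined at 8.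

**Further compounds**
F1 | step 6 | 2,4-bis(4-methoxybenzyl)-3-[2-(4-methoxyphenyl)ethyl]-1,5-bis(trimethylsilyloxy)bicyclo[3.1.0]hexane (mixture of diastereomers) | COc1ccc(CCC2C(Cc3ccc(OC)cc3)C3(O[Si](C)(C)C)CC3(O[Si](C)(C)C)C2Cc2ccc(OC)cc2)cc1
F2 | step 6 | 4,6-bis(4-methoxybenzyl)-5-[2-(4-methoxyphenyl)ethyl]cyclohexane-1,3-dione (mixture of diastereomers) | COc1ccc(CCC2C(Cc3ccc(OC)cc3)C(=O)CC(=O)C2Cc2ccc(OC)cc2)cc1
F3 | step 6 | 2-bromo-4,6-bis(4-methoxybenzyl)-5-[2-(4-methoxyphenyl)ethyl]cyclohexane-1,3-dione (mixture of diastereomers) | COc1ccc(CCC2C(Cc3ccc(OC)cc3)C(=O)C(Br)C(=O)C2Cc2ccc(OC)cc2)cc1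
F4 | step 7 | 1,5-dimethoxy-2,4-bis(4-methoxybenzyl)-3-[2-(4-methoxyphenyl)ethyl]benzene | COc1ccc(CCc2c(Cc3ccc(OC)cc3)c(OC)cc(OC)c2Cc2ccc(OC)cc2)cc1
F5 | step 4 | tetramethyl 1,5-bis(4-methoxyphenyl)-3-[2-(4-methoxyphenyl)ethyl]pentane-2,2,4,4-tetracarboxylate | COc1ccc(CCC(C(Cc2ccc(OC)cc2)(C(=O)OC)C(=O)OC)C(Cc2ccc(OC)cc2)(C(=O)OC)C(=O)OC)cc1
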